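**Plan**
- Retrosynthesis: the C3–O acyl bond is cut first (trienoic acid), then C7=C11 (aldol/dehydration, C12 carried as an aldehyde), then C5–C10 and C1–C2 in one operation (intramolecular Diels–Alder), and in the open chain C10=C1 (Horner–Wadsworth–Emmons) and C5–C6 (B-alkyl Suzuki).
- Enabling feature: ring A carries its oxygen on C3 next to the methyl-bearing C4, the imprint of a 2-silyloxy diene C2=C3–C4=C5, and the four carbons C6–C9 of ring B tie the diene end C5 to C10. Rings A and B are therefore one folded triene whose C1 activator (PhSO2) can be lost afterwards.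
- Forward: the (E)-enol triflate of ethyl 2-methylacetoacetate and a vinyl carbinol from methyl (S)-glycerate are joined at C5–C6. C8 is ketalised, C3 becomes the methyl ketone and C10 the vinyl sulfone. Enol silylation and heating close rings A and B together; ring A is then reduced, ring B receives its side chain, and the trienoate goes on last.
- Stereochemistry: C9 is bought with the glycerate and directs C5 and C10 in the cycloaddition. C4 comes from protonation anti to the C5 methyl and C3 from a thermodynamic dissolving-metal reduction. The C4=C5 geometry comes from the enol triflate, the C7=C11 geometry from the steric and dipolar preference of the enone, and the trienoate geometry from Horner–Wadsworth–Emmons olefination.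

Key step: step 13

Remark: eremophilane numbering is used throughout, also for open-chain precursors (ring A = C1–C5, C10; ring B = C5–C10; C14 on C4, C15 on C5, C11–C13 on C7); α is the face of H-10, β the face of the C5 methyl; TBS = tert-butyldimethylsilyl, TES = triethylsilyl.

**Route**

Step 1
Reactants: 1 ethyl 2-methylacetoacetate
Product: 2 ethyl (E)-2-methyl-3-(trifluoromethylsulfonyloxy)but-2-enoate
Conditions: Tf2O, aq Me4NOH, hexanes, 5 °C
Reagents that add atoms: triflic anhydride, O=S(=O)(OS(=O)(=O)C(F)(F)F)C(F)(F)F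
Why: O-triflation of the β-keto ester enolate under non-chelating conditions, where the free ammonium enolate adopts the dipole-minimised W shape, so the triflate should end up trans to the ester (E).

Step 2
Reactants: 3 methyl (S)-2,2-dimethyl-1,3-dioxolane-4-carboxylate
Product: 4 methyl (S)-2,3-dihydroxypropanoate
Conditions: TsOH·H2O (cat.), MeOH, rt
Reagents that add atoms: none
Why: Acid-catalysed transacetalisation to methanol frees the diol while the stereocentre (the future C9) is not touched.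

Step 3
Reactants: 4 methyl (S)-2,3-dihydroxypropanoate
Product: 5 methyl (S)-2,3-bis(TBSO)propanoate
Conditions: TBSCl, imidazole, DMF, rt
Reagents that add atoms: tert-butyldimethylsilyl chloride, CC(C)(C)[Si](C)(C)Cl
Why: Imidazole-promoted silyl ether formation on both hydroxyls, which gives one protecting group for C9 and C10 that can later be removed selectively at the primary position.

Step 4
Reactants: 5 methyl (S)-2,3-bis(TBSO)propanoate
Product: 7 (4S)-4,5-bis(TBSO)pent-1-en-3-ol (both C3 epimers), via aldehyde 6 (not isolated)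
Conditions: i-Bu2AlH, CH2Cl2, −78 °C; then CH2=CHMgBr, −78 → 0 °C
Reagents that add atoms: vinylmagnesium bromide, C=C[Mg]Br
Why: Half-reduction of the ester to the aluminium hemiacetal followed by Grignard addition in the same flask keeps the epimerisable α-silyloxy aldehyde from being handled, and the carbinol configuration (C8) is irrelevant because it is oxidised in step 6.

Step 5
Reactants: 7 (4S)-4,5-bis(TBSO)pent-1-en-3-ol; 2 ethyl (E)-2-methyl-3-(trifluoromethylsulfonyloxy)but-2-enoate
Product: 9 ethyl (2E,7S)-7,8-bis(TBSO)-6-hydroxy-2,3-dimethyloct-2-enoate (both C6 epimers), via alkylborane 8 (not isolated)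
Conditions: 9-BBN (2.2 equiv), THF, 0 °C → rt; then 2, PdCl2(dppf), AsPh3, Cs2CO3, DMF–H2O, rt
Reagents that add atoms: none
Why: Anti-Markovnikov hydroboration (the free hydroxyl consumes the second equivalent of borane) and B-alkyl Suzuki–Miyaura coupling, in which zerovalent palladium inserts into the C–OTf bond and couples with retention, so C6 should stand trans to the ester on the tetrasubstituted C4=C5 alkene.

Step 6
Reactants: 9 ethyl (2E,7S)-7,8-bis(TBSO)-6-hydroxy-2,3-dimethyloct-2-enoate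
Product: 10 ethyl (2E,7S)-7,8-bis(TBSO)-2,3-dimethyl-6-oxooct-2-enoate
Conditions: Dess–Martin periodinane, NaHCO3, CH2Cl2, rt
Reagents that add atoms: none
Why: Dess–Martin oxidation of the secondary alcohol gives the C8 ketone under buffered, non-basic conditions that should leave the adjacent C9 stereocentre alone.

Step 7
Reactants: 10 ethyl (2E,7S)-7,8-bis(TBSO)-2,3-dimethyl-6-oxooct-2-enoate
Product: 11 ethyl (E)-5-{2-[(S)-1,2-bis(TBSO)ethyl]-1,3-dioxolan-2-yl}-2,3-dimethylpent-2-enoate
Conditions: Me3SiOCH2CH2OSiMe3, Me3SiOTf (cat.), CH2Cl2, −78 → −20 °C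
Reagents that add atoms: 1,2-bis(trimethylsilyloxy)ethane, C[Si](C)(C)OCCO[Si](C)(C)C
Why: Noyori ketalisation works at low temperature without enolising the α-silyloxy ketone, and the dioxolane masks C8 against the organometallic, enolisation and thermal steps that follow.

Step 8
Reactants: 11 ethyl (E)-5-{2-[(S)-1,2-bis(TBSO)ethyl]-1,3-dioxolan-2-yl}-2,3-dimethylpent-2-enoate
Product: 13 (E)-6-{2-[(S)-1,2-bis(TBSO)ethyl]-1,3-dioxolan-2-yl}-3,4-dimethylhex-3-en-2-one, via Weinreb amide 12 (not isolated)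
Conditions: MeNH(OMe)·HCl, i-PrMgCl, THF, −20 → 0 °C; then MeMgBr, 0 °C
Reagents that add atoms: methylmagnesium bromide, C[Mg]Br
Why: Weinreb ketone synthesis in one flask, in which the magnesium amide converts the ester into the N-methoxy-N-methylamide and its chelated tetrahedral adduct with MeMgBr stops at the methyl ketone (C2–C3).

Step 9
Reactants: 13 (E)-6-{2-[(S)-1,2-bis(TBSO)ethyl]-1,3-dioxolan-2-yl}-3,4-dimethylhex-3-en-2-one
Product: 14 (E)-6-{2-[(S)-1-(TBSO)-2-hydroxyethyl]-1,3-dioxolan-2-yl}-3,4-dimethylhex-3-en-2-one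
Conditions: HF·pyridine, pyridine, THF, 0 °C
Reagents that add atoms: none
Why: Buffered HF removes the primary silyl ether much faster than the hindered secondary one (steric differentiation in desilylation), and the ketal tolerates the weakly acidic medium.

Step 10
Reactants: 14 (E)-6-{2-[(S)-1-(TBSO)-2-hydroxyethyl]-1,3-dioxolan-2-yl}-3,4-dimethylhex-3-en-2-one
Product: 15 (S)-2-(TBSO)-2-{2-[(E)-3,4-dimethyl-5-oxohex-3-en-1-yl]-1,3-dioxolan-2-yl}acetaldehyde
Conditions: Dess–Martin periodinane, NaHCO3, CH2Cl2, 0 °C → rt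
Reagents that add atoms: none
Why: Dess–Martin oxidation gives the α-silyloxy aldehyde (C10) under buffered conditions, and it is used crude so that C9 cannot epimerise.

Step 11
Reactants: 15 (S)-2-(TBSO)-2-{2-[(E)-3,4-dimethyl-5-oxohex-3-en-1-yl]-1,3-dioxolan-2-yl}acetaldehyde; 16 diethyl (phenylsulfonyl)methylphosphonate
Product: 17 (E)-6-{2-[(1S,2E)-1-(TBSO)-3-(phenylsulfonyl)prop-2-en-1-yl]-1,3-dioxolan-2-yl}-3,4-dimethylhex-3-en-2-one
Conditions: NaH, THF, 0 °C
Reagents that add atoms: none
Why: Horner–Wadsworth–Emmons olefination with the sulfonyl-stabilised phosphonate anion is E-selective and reacts with the aldehyde only, the hindered methyl ketone being far slower.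

Step 12
Reactants: 17 (E)-6-{2-[(1S,2E)-1-(TBSO)-3-(phenylsulfonyl)prop-2-en-1-yl]-1,3-dioxolan-2-yl}-3,4-dimethylhex-3-en-2-one
Product: 18 (3E)-2-(TBSO)-3,4-dimethyl-6-{2-[(1S,2E)-1-(TBSO)-3-(phenylsulfonyl)prop-2-en-1-yl]-1,3-dioxolan-2-yl}hexa-1,3-diene
Conditions: TBSOTf, Et3N, CH2Cl2, −78 → 0 °C
Reagents that add atoms: tert-butyldimethylsilyl triflate, CC(C)(C)[Si](C)(C)OS(=O)(=O)C(F)(F)F
Why: Soft enolisation (silyl triflate and amine) removes the methyl proton of the twisted, poorly conjugated ketone and gives the cross-conjugated 2-silyloxy diene under conditions mild enough for the γ-silyloxy vinyl sulfone.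

Step 13
Reactants: 18 (3E)-2-(TBSO)-3,4-dimethyl-6-{2-[(1S,2E)-1-(TBSO)-3-(phenylsulfonyl)prop-2-en-1-yl]-1,3-dioxolan-2-yl}hexa-1,3-diene
Product: 19 (1S,5S,9S,10R)-3,9α-bis(TBSO)-8,8-(ethylenedioxy)-1α-(phenylsulfonyl)-11,12,13-trinoreremophil-3-ene (trans-fused, 5β-methyl, 10α-H)
Conditions: toluene (0.01 M), BHT, Et3N (trace), sealed tube, 170 °C
Reagents that add atoms: none
Why: Thermal type 1 intramolecular Diels–Alder reaction, a concerted but asynchronous suprafacial [4+2] addition of the electron-rich 2-silyloxy diene C2=C3–C4=C5 across the electron-poor (E)-vinyl sulfone C10=C1, whose closest precedent is the cyclisation of 1-sulfonyl-1,7,9-decatrienes to trans-fused bicycles. Ring A (a cyclohexene that keeps C3=C4 as the silyl enol ether) is closed by the two new bonds C5–C10 and C1–C2, and ring B (C5–C6–C7–C8–C9–C10) is closed as a six-membered ring by the C5–C10 bond through the four-atom tether. C5 and C10 are set relative to each other by the anti, sulfone-endo arrangement with the tether in a chair, the only one that keeps the C4 methyl (cis to C6) clear of the tether, which gives the trans fusion with the inside methyl on C5 anti to H-10; C1 follows from the (E)-geometry of the dienophile and is deleted in step 14. The absolute sense comes from C9, whose silyloxy group takes the equatorial site of the chair, anti to the forming C5–C10 bond, because the axial alternative would be 1,3-diaxial to the C5 methyl. The step needs facial and endo/exo selectivity and a rate above that of the 1,5-hydrogen shift of the (Z)-methyl diene; the donor oxygen on C3, the gem-dialkoxy effect of the C8 ketal and the tether, which overrides the electronic regiochemical preference of the diene, are what should secure it.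

Step 14
Reactants: 19 Diels–Alder adduct
Product: 21 (4R,5S,9S,10R)-9α-(TBSO)-8,8-(ethylenedioxy)-11,12,13-trinoreremophil-1-en-3-one, via β-sulfonyl ketone 20 (not isolated)
Conditions: Bu4NF, AcOH, THF, −20 °C; then DBU, 0 °C → rt
Reagents that add atoms: none
Why: Fluoride cleaves the silyl enol ether and C4 is protonated from the α face, anti to the axial C5 methyl (4β-methyl, also the more stable epimer), after which E1cB β-elimination of benzenesulfinate removes the activator and leaves the C1=C2 enone.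

Step 15
Reactants: 21 enone
Product: 23 (3R,4R,5R,9S,10R)-9α-(TBSO)-8,8-(ethylenedioxy)-11,12,13-trinoreremophilan-3α-ol, via saturated ketone 22 (not isolated)
Conditions: Li, NH3(l)–THF, EtOH, −78 → −33 °C; then NH4Cl
Reagents that add atoms: none
Why: Dissolving-metal (Birch-type) reduction first saturates the enone and then reduces the ketone under thermodynamic control to the equatorial 3α-alcohol, the epimer that hydride reagents would disfavour because axial delivery is blocked by the syn-axial C5 methyl.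

Step 16
Reactants: 23 ketal alcohol
Product: 24 (3R,4R,5R,9S,10R)-3α-hydroxy-9α-(TBSO)-11,12,13-trinoreremophilan-8-one
Conditions: TsOH·H2O, acetone–H2O, 50 °C
Reagents that add atoms: water, O
Why: Acid-catalysed ketal hydrolysis (transketalisation to acetone) frees the C8 ketone, and the equatorial C9 silyloxy group is the stable epimer, so enolisation cannot scramble C9.

Step 17
Reactants: 24 hydroxy ketone
Product: 25 (3R,4R,5R,9S,10R)-3α-(TESO)-9α-(TBSO)-11,12,13-trinoreremophilan-8-one
Conditions: Et3SiCl, imidazole, CH2Cl2, 0 °C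
Reagents that add atoms: chlorotriethylsilane, CC[Si](Cl)(CC)CC
Why: Silyl ether formation on the only free hydroxyl, with TES chosen because it falls together with the acetal in step 20 while the TBS ether at C9 stays.

Step 18
Reactants: 25 TES ether ketone; 26 1,1-dimethoxypropan-2-one
Product: 27 11-hydroxy-12,12-dimethoxy-3α-(TESO)-9α-(TBSO)eremophilan-8-one (mixture at C7 and C11)
Conditions: LiN(i-Pr)2, THF, −78 °C; CeCl3, −78 °C; then 26; AcOH, −78 °C
Reagents that add atoms: none
Why: Kinetic enolate formation on the CH2 side (C7, not the hindered silyloxy-bearing C9) and crossed aldol addition through the cerium enolate, which suppresses proton transfer to the enolisable but activated α,α-dialkoxy ketone; the new centres at C7 and C11 are erased in step 19.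

Step 19
Reactants: 27 aldol
Product: 29 (E)-12,12-dimethoxy-3α-(TESO)-9α-(TBSO)eremophil-7(11)-en-8-one, via mesylate 28 (not isolated)
Conditions: MsCl, Et3N, CH2Cl2, 0 °C; then DBU, rt → 40 °C
Reagents that add atoms: none
Why: Sulfene mesylation of the tertiary alcohol and E1cB dehydration under equilibrating base, where the branched dimethoxymethyl group should take the site anti to the C8 carbonyl (syn to C6), as the larger β-substituent does in alkylidene cyclohexanones, leaving C13 cis to the carbonyl (E).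

Step 20
Reactants: 29 enone acetal
Product: 31 (E)-3α-hydroxy-8-oxo-9α-(TBSO)eremophil-7(11)-en-12-al, via hydroxy acetal 30 (not isolated)
Conditions: TsOH·H2O (cat.), acetone–H2O, rt
Reagents that add atoms: water, O
Why: Mild aqueous acid hydrolysis removes the TES ether and the dimethyl acetal while the hindered C9 TBS ether survives, and the trans arrangement of the two carbonyls on C7=C11 is also the thermodynamically preferred enedione geometry.

Step 21
Reactants: 32 (E)-non-3-en-2-one; 33 triethyl 4-phosphonocrotonate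
Product: 34 ethyl (2E,4E,6E)-5-methyldodeca-2,4,6-trienoate
Conditions: LiN(SiMe3)2, THF, −78 °C → rt
Reagents that add atoms: none
Why: Vinylogous Horner–Wadsworth–Emmons olefination of the methyl ketone, trans-selective at both new alkenes; any minor 4Z isomer is removed by chromatography or equilibrated with a trace of iodine.

Step 22
Reactants: 34 ethyl (2E,4E,6E)-5-methyldodeca-2,4,6-trienoate
Product: 35 (2E,4E,6E)-5-methyldodeca-2,4,6-trienoic acid
Conditions: LiOH, THF–MeOH–H2O, rt; then aq HCl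
Reagents that add atoms: lithium hydroxide, [Li+].[OH-]
Why: Saponification of the ester, which does not disturb the triene geometry at room temperature.

Step 23
Reactants: 35 (2E,4E,6E)-5-methyldodeca-2,4,6-trienoic acid; 31 (E)-3α-hydroxy-8-oxo-9α-(TBSO)eremophil-7(11)-en-12-al
Product: 37 (E)-8,12-dioxo-9α-(TBSO)eremophil-7(11)-en-3α-yl (2E,4E,6E)-5-methyldodeca-2,4,6-trienoate, via mixed anhydride 36 (not isolated)
Conditions: 2,4,6-Cl3C6H2COCl, Et3N, THF, rt; then 31, DMAP, toluene, rt
Reagents that add atoms: none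
Why: Yamaguchi esterification, in which DMAP transfers the trienoyl group from the mixed anhydride to the equatorial C3 alcohol, the only free hydroxyl in 31.

Step 24
Reactants: 37 trienoate enal
Product: 38 (E)-12-hydroxy-8-oxo-9α-(TBSO)eremophil-7(11)-en-3α-yl (2E,4E,6E)-5-methyldodeca-2,4,6-trienoate
Conditions: LiAlH(Ot-Bu)3, THF, −78 °C
Reagents that add atoms: none
Why: Chemoselective 1,2-reduction of the aldehyde by a bulky, mild hydride, which should leave the hindered C8 ketone and the ester alone and cannot add conjugatively because both alkene carbons are fully substituted.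

Step 25
Reactants: 38 silyl-protected target
Product: 39 (3R,4R,5R,9S,10R)-9α,12-dihydroxy-8-oxoeremophil-7(11)E-en-3α-yl (2E,4E,6E)-5-methyldodeca-2,4,6-trienoate (target)
Conditions: HF·pyridine, THF, 0 °C → rt
Reagents that add atoms: none
Why: Fluoride-mediated desilylation frees the C9 hydroxyl under weakly acidic conditions that should spare the trienoate, the enone and the allylic alcohol.

**Compound list**
1 | ethyl 2-methylacetoacetate | CCOC(=O)C(C)C(C)=O | starting material
2 | ethyl (E)-2-methyl-3-(trifluoromethylsulfonyloxy)but-2-enoate | CCOC(=O)/C(C)=C(\C)OS(=O)(=O)C(F)(F)F | intermediate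
3 | methyl (S)-2,2-dimethyl-1,3-dioxolane-4-carboxylate | COC(=O)[C@@H]1COC(C)(C)O1 | starting material
4 | methyl (S)-2,3-dihydroxypropanoate | COC(=O)[C@@H](O)CO | intermediate
5 | methyl (S)-2,3-bis(TBSO)propanoate | COC(=O)[C@@H](O[Si](C)(C)C(C)(C)C)CO[Si](C)(C)C(C)(C)C | intermediate
6 | (S)-2,3-bis(TBSO)propanal, held as its aluminium hemiacetal (not isolated) | O=C[C@@H](O[Si](C)(C)C(C)(C)C)CO[Si](C)(C)C(C)(C)C | intermediate
7 | (4S)-4,5-bis(TBSO)pent-1-en-3-ol, both C3 epimers | C=CC(O)[C@@H](O[Si](C)(C)C(C)(C)C)CO[Si](C)(C)C(C)(C)C | intermediate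
8 | 9-BBN adduct of 7: C-borane at the former terminal carbon (C6), O-borinate at the carbinol (not isolated) | C1CCC2CCCC1B2CCC(OB1C2CCCC1CCC2)[C@@H](O[Si](C)(C)C(C)(C)C)CO[Si](C)(C)C(C)(C)C | intermediate
9 | ethyl (2E,7S)-7,8-bis(TBSO)-6-hydroxy-2,3-dimethyloct-2-enoate, both C6 epimers | CCOC(=O)/C(C)=C(\C)CCC(O)[C@@H](O[Si](C)(C)C(C)(C)C)CO[Si](C)(C)C(C)(C)C | intermediate
10 | ethyl (2E,7S)-7,8-bis(TBSO)-2,3-dimethyl-6-oxooct-2-enoate | CCOC(=O)/C(C)=C(\C)CCC(=O)[C@@H](O[Si](C)(C)C(C)(C)C)CO[Si](C)(C)C(C)(C)C | intermediate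
11 | ethyl (E)-5-{2-[(S)-1,2-bis(TBSO)ethyl]-1,3-dioxolan-2-yl}-2,3-dimethylpent-2-enoate | CCOC(=O)/C(C)=C(\C)CCC1(OCCO1)[C@@H](O[Si](C)(C)C(C)(C)C)CO[Si](C)(C)C(C)(C)C | intermediate
12 | (E)-5-{2-[(S)-1,2-bis(TBSO)ethyl]-1,3-dioxolan-2-yl}-N-methoxy-N,2,3-trimethylpent-2-enamide (not isolated) | CON(C)C(=O)/C(C)=C(\C)CCC1(OCCO1)[C@@H](O[Si](C)(C)C(C)(C)C)CO[Si](C)(C)C(C)(C)C | intermediate
13 | (E)-6-{2-[(S)-1,2-bis(TBSO)ethyl]-1,3-dioxolan-2-yl}-3,4-dimethylhex-3-en-2-one | CC(=O)/C(C)=C(\C)CCC1(OCCO1)[C@@H](O[Si](C)(C)C(C)(C)C)CO[Si](C)(C)C(C)(C)C | intermediate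
14 | (E)-6-{2-[(S)-1-(TBSO)-2-hydroxyethyl]-1,3-dioxolan-2-yl}-3,4-dimethylhex-3-en-2-one | CC(=O)/C(C)=C(\C)CCC1(OCCO1)[C@@H](O[Si](C)(C)C(C)(C)C)CO | intermediate
15 | (S)-2-(TBSO)-2-{2-[(E)-3,4-dimethyl-5-oxohex-3-en-1-yl]-1,3-dioxolan-2-yl}acetaldehyde | CC(=O)/C(C)=C(\C)CCC1(OCCO1)[C@@H](O[Si](C)(C)C(C)(C)C)C=O | intermediate
16 | diethyl (phenylsulfonyl)methylphosphonate | CCOP(=O)(CS(=O)(=O)c1ccccc1)OCC | starting material
17 | (E)-6-{2-[(1S,2E)-1-(TBSO)-3-(phenylsulfonyl)prop-2-en-1-yl]-1,3-dioxolan-2-yl}-3,4-dimethylhex-3-en-2-one | CC(=O)/C(C)=C(\C)CCC1(OCCO1)[C@@H](O[Si](C)(C)C(C)(C)C)/C=C/S(=O)(=O)c1ccccc1 | intermediate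
18 | (3E)-2-(TBSO)-3,4-dimethyl-6-{2-[(1S,2E)-1-(TBSO)-3-(phenylsulfonyl)prop-2-en-1-yl]-1,3-dioxolan-2-yl}hexa-1,3-diene (cycloaddition precursor) | C=C(O[Si](C)(C)C(C)(C)C)/C(C)=C(\C)CCC1(OCCO1)[C@@H](O[Si](C)(C)C(C)(C)C)/C=C/S(=O)(=O)c1ccccc1 | intermediate
19 | (1S,5S,9S,10R)-3,9α-bis(TBSO)-8,8-(ethylenedioxy)-1α-(phenylsulfonyl)-11,12,13-trinoreremophil-3-ene (trans-fused cycloadduct) | CC1=C(O[Si](C)(C)C(C)(C)C)C[C@H](S(=O)(=O)c2ccccc2)[C@H]3[C@H](O[Si](C)(C)C(C)(C)C)C4(OCCO4)CC[C@]13C | intermediate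
20 | (1S,4R,5R,9S,10R)-9α-(TBSO)-8,8-(ethylenedioxy)-1α-(phenylsulfonyl)-11,12,13-trinoreremophilan-3-one (not isolated) | C[C@H]1C(=O)C[C@H](S(=O)(=O)c2ccccc2)[C@H]3[C@H](O[Si](C)(C)C(C)(C)C)C4(OCCO4)CC[C@]13C | intermediate
21 | (4R,5S,9S,10R)-9α-(TBSO)-8,8-(ethylenedioxy)-11,12,13-trinoreremophil-1-en-3-one | C[C@H]1C(=O)C=C[C@H]2[C@H](O[Si](C)(C)C(C)(C)C)C3(OCCO3)CC[C@]12C | intermediate
22 | (4R,5S,9S,10R)-9α-(TBSO)-8,8-(ethylenedioxy)-11,12,13-trinoreremophilan-3-one (not isolated) | C[C@H]1C(=O)CC[C@H]2[C@H](O[Si](C)(C)C(C)(C)C)C3(OCCO3)CC[C@]12C | intermediate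
23 | (3R,4R,5R,9S,10R)-9α-(TBSO)-8,8-(ethylenedioxy)-11,12,13-trinoreremophilan-3α-ol | C[C@H]1[C@H](O)CC[C@H]2[C@H](O[Si](C)(C)C(C)(C)C)C3(OCCO3)CC[C@]12C | intermediate
24 | (3R,4R,5R,9S,10R)-3α-hydroxy-9α-(TBSO)-11,12,13-trinoreremophilan-8-one | C[C@H]1[C@H](O)CC[C@H]2[C@H](O[Si](C)(C)C(C)(C)C)C(=O)CC[C@]12C | intermediate
25 | (3R,4R,5R,9S,10R)-3α-(TESO)-9α-(TBSO)-11,12,13-trinoreremophilan-8-one | C[C@H]1[C@H](O[Si](CC)(CC)CC)CC[C@H]2[C@H](O[Si](C)(C)C(C)(C)C)C(=O)CC[C@]12C | intermediate
26 | 1,1-dimethoxypropan-2-one | CC(=O)C(OC)OC | starting material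
27 | 11-hydroxy-12,12-dimethoxy-3α-(TESO)-9α-(TBSO)eremophilan-8-one, mixture at C7 and C11 | C[C@H]1[C@H](O[Si](CC)(CC)CC)CC[C@H]2[C@H](O[Si](C)(C)C(C)(C)C)C(=O)C(C(C)(O)C(OC)OC)C[C@]12C | intermediate
28 | 11-methanesulfonate of 27 (not isolated) | C[C@H]1[C@H](O[Si](CC)(CC)CC)CC[C@H]2[C@H](O[Si](C)(C)C(C)(C)C)C(=O)C(C(C)(OS(C)(=O)=O)C(OC)OC)C[C@]12C | intermediate
29 | (E)-12,12-dimethoxy-3α-(TESO)-9α-(TBSO)eremophil-7(11)-en-8-one | C[C@H]1[C@H](O[Si](CC)(CC)CC)CC[C@H]2[C@H](O[Si](C)(C)C(C)(C)C)C(=O)/C(=C(\C)C(OC)OC)C[C@]12C | intermediate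
30 | (E)-3α-hydroxy-12,12-dimethoxy-9α-(TBSO)eremophil-7(11)-en-8-one (not isolated) | C[C@H]1[C@H](O)CC[C@H]2[C@H](O[Si](C)(C)C(C)(C)C)C(=O)/C(=C(\C)C(OC)OC)C[C@]12C | intermediate
31 | (E)-3α-hydroxy-8-oxo-9α-(TBSO)eremophil-7(11)-en-12-al | C[C@H]1[C@H](O)CC[C@H]2[C@H](O[Si](C)(C)C(C)(C)C)C(=O)/C(=C(\C)C=O)C[C@]12C | intermediate
32 | (E)-non-3-en-2-one | CCCCC/C=C/C(C)=O | starting material
33 | triethyl 4-phosphonocrotonate | CCOC(=O)/C=C/CP(=O)(OCC)OCC | starting material
34 | ethyl (2E,4E,6E)-5-methyldodeca-2,4,6-trienoate | CCCCC/C=C/C(C)=C/C=C/C(=O)OCC | intermediate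
35 | (2E,4E,6E)-5-methyldodeca-2,4,6-trienoic acid | CCCCC/C=C/C(C)=C/C=C/C(=O)O | intermediate
36 | mixed anhydride of 35 with 2,4,6-trichlorobenzoic acid (not isolated) | CCCCC/C=C/C(C)=C/C=C/C(=O)OC(=O)c1c(Cl)cc(Cl)cc1Cl | intermediate
37 | (E)-8,12-dioxo-9α-(TBSO)eremophil-7(11)-en-3α-yl (2E,4E,6E)-5-methyldodeca-2,4,6-trienoate | CCCCC/C=C/C(C)=C/C=C/C(=O)O[C@@H]1CC[C@H]2[C@H](O[Si](C)(C)C(C)(C)C)C(=O)/C(=C(\C)C=O)C[C@]2(C)[C@H]1C | intermediate
38 | (E)-12-hydroxy-8-oxo-9α-(TBSO)eremophil-7(11)-en-3α-yl (2E,4E,6E)-5-methyldodeca-2,4,6-trienoate | CCCCC/C=C/C(C)=C/C=C/C(=O)O[C@@H]1CC[C@H]2[C@H](O[Si](C)(C)C(C)(C)C)C(=O)/C(=C(\C)CO)C[C@]2(C)[C@H]1C | intermediate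
39 | (3R,4R,5R,9S,10R)-9α,12-dihydroxy-8-oxoeremophil-7(11)E-en-3α-yl (2E,4E,6E)-5-methyldodeca-2,4,6-trienoate (CNP0226738.2) | CCCCC/C=C/C(C)=C/C=C/C(=O)O[C@@H]1CC[C@H]2[C@H](O)C(=O)/C(=C(\C)CO)C[C@]2(C)[C@H]1C | target

**Step count**
Total: 25 steps. Longest linear sequence: 22 steps (3 → 39 through steps 2–20 and 23–25); steps 1, 21 and 22 are convergent branches.

**Steps most likely to fail**

Step 13 (cycloaddition). The diene terminus C5 is fully substituted and carries a (Z)-methyl, so the [4+2] closure may be slow enough for the 1,5-hydrogen shift of that diene, thermal loss of the enol ether, or leakage through the exo (cis-fused) transition state to compete. The fallback changes the activator from sulfonyl to nitro and sets out from aldehyde 15. A Henry reaction with nitromethane (catalytic Et3N) should give the nitro alcohol F1. Dehydration (MsCl, i-Pr2NEt, −20 °C) should give the (E)-nitroalkene F2, and soft enolisation (TBSOTf, i-Pr2NEt, −78 °C) the nitro triene F3. Nitroalkenes are much stronger dienophiles than vinyl sulfones and are known to give trans-fused decalins intramolecularly, so F3 should close near 80 °C through the same chair, activator-endo arrangement to the nitro cycloadduct F4. Treatment of F4 with Bu4NF/AcOH and then DBU should cleave the enol ether and expel nitrous acid, and the route is rejoined at enone 21.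

Step 16 (ketal hydrolysis). The dioxolane sits next to the electron-withdrawing C9 silyloxy group and may hydrolyse so slowly that loss of the C9 silyl ether or an acid-induced ketol shift competes. The fallback sets out from 23 and gives up the selective deprotection. Exhaustive hydrolysis (3 M HCl, THF, 50 °C) should give the dihydroxy ketone F5. Et3SiCl/imidazole at −20 °C should then silylate only the unhindered equatorial C3 hydroxyl, giving the mono-TES ether F6, since the C9 hydroxyl is flanked by the ring fusion and the ketone. TBSOTf/2,6-lutidine at −78 °C caps C9, and the route is rejoined at 25.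

Step 19 (dehydration and C7=C11 geometry). The elimination may run toward the methyl group (deconjugated isomer), may not equilibrate fully to the E alkene, or may be undercut by retro-aldol cleavage. The fallback sets out from 25 and builds C12 by oxidation instead. The lithium enolate with acetone should give the acetone aldol F7, and MsCl/Et3N then DBU the isopropylidene ketone F8, which has no alkene geometry to control. SeO2 in dioxane at 80 °C, which in β,β-dimethyl enones oxidises the γ-methyl trans to the carbonyl through to the aldehyde, should then give the TES-protected enal F9, whose trans-enedione geometry is also the thermodynamic one. TsOH·H2O in acetone–H2O removes the TES ether, and the route is rejoined at 31.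

Further compounds
F1 | step 13 | (S)-configured nitro alcohol from 15 and nitromethane (C10 carbinol, both epimers) | CC(=O)/C(C)=C(\C)CCC1(OCCO1)[C@@H](O[Si](C)(C)C(C)(C)C)C(O)C[N+](=O)[O-]
F2 | step 13 | (E)-6-{2-[(1S,2E)-1-(TBSO)-3-nitroprop-2-en-1-yl]-1,3-dioxolan-2-yl}-3,4-dimethylhex-3-en-2-one | CC(=O)/C(C)=C(\C)CCC1(OCCO1)[C@@H](O[Si](C)(C)C(C)(C)C)/C=C/[N+](=O)[O-]
F3 | step 13 | (3E)-2-(TBSO)-3,4-dimethyl-6-{2-[(1S,2E)-1-(TBSO)-3-nitroprop-2-en-1-yl]-1,3-dioxolan-2-yl}hexa-1,3-diene | C=C(O[Si](C)(C)C(C)(C)C)/C(C)=C(\C)CCC1(OCCO1)[C@@H](O[Si](C)(C)C(C)(C)C)/C=C/[N+](=O)[O-]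
F4 | step 13 | 3,9α-bis(TBSO)-8,8-(ethylenedioxy)-1α-nitro-11,12,13-trinoreremophil-3-ene (trans-fused) | CC1=C(O[Si](C)(C)C(C)(C)C)C[C@H]([N+](=O)[O-])[C@H]2[C@H](O[Si](C)(C)C(C)(C)C)C3(OCCO3)CC[C@]12C
F5 | step 16 | (3R,4R,5R,9S,10R)-3α,9α-dihydroxy-11,12,13-trinoreremophilan-8-one | C[C@H]1[C@H](O)CC[C@H]2[C@H](O)C(=O)CC[C@]12C
F6 | step 16 | (3R,4R,5R,9S,10R)-9α-hydroxy-3α-(TESO)-11,12,13-trinoreremophilan-8-one | C[C@H]1[C@H](O[Si](CC)(CC)CC)CC[C@H]2[C@H](O)C(=O)CC[C@]12C
F7 | step 19 | 11-hydroxy-3α-(TESO)-9α-(TBSO)eremophilan-8-one (C7 epimers) | C[C@H]1[C@H](O[Si](CC)(CC)CC)CC[C@H]2[C@H](O[Si](C)(C)C(C)(C)C)C(=O)C(C(C)(C)O)C[C@]12C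
F8 | step 19 | 3α-(TESO)-9α-(TBSO)eremophil-7(11)-en-8-one | C[C@H]1[C@H](O[Si](CC)(CC)CC)CC[C@H]2[C@H](O[Si](C)(C)C(C)(C)C)C(=O)C(=C(C)C)C[C@]12C
F9 | step 19 | (E)-8-oxo-3α-(TESO)-9α-(TBSO)eremophil-7(11)-en-12-al | C[C@H]1[C@H](O[Si](CC)(CC)CC)CC[C@H]2[C@H](O[Si](C)(C)C(C)(C)C)C(=O)/C(=C(\C)C=O)C[C@]12C
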